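**Retrosynthetic overview**
- C7–OH: hydroxyl-directed reduction of a C7 ketone, with hydride delivered from the 8α-OH side.
- C6–OAc: tether-directed α′-acetoxylation of the 8α-hydroxy-7-ketone (C–O bond, proposed new method).
- C8–OH and C7=O: ketohydroxylation of a Δ7 alkene from the α face (C–O bond).
- Enone: dehydrogenation of the C13 methyl ketone. Δ7 alkene: dehydration of the 8α-ol followed by olefin isomerisation.
- Rings A and B (C5, C9, C10) come intact from sclareol, so no ring is formed.

Assumption: labdane numbering is used (C8 carries the tertiary OH, C9 the side chain, C10 the angular methyl), and the target SMILES is read as (11E)-6α-acetoxy-7β,8α-dihydroxy-14,15-dinorlabd-11-en-13-one of the normal labdane series (5α-H, 9α-H, 10β-CH3).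

**Step 1**
Reactants: 1 sclareol
Product: 4 hydroxy ketone 8α-hydroxy-14,15-dinorlabdan-13-one, via tetraol 2 (not isolated), via hydroxy aldehyde 3 (not isolated)
Conditions: OsO4 (2 mol%), NaIO4 (3.5 equiv), THF/H2O, 45 °C
Reagents that add atoms: none
Why: Lemieux–Johnson oxidation: catalytic OsO4 dihydroxylates the only C=C and periodate cleaves the 13,14,15-triol unit twice (C14–C15, then C13–C14), leaving the C13 methyl ketone while the 8α-OH and all ring stereocentres are untouched.

**Step 2**
Reactants: 4 hydroxy ketone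
Product: 5 exocyclic alkene 14,15-dinorlabd-8(17)-en-13-one
Conditions: SOCl2 (1.5 equiv), pyridine, CH2Cl2, −78 °C
Reagents that add atoms: none
Why: E2 elimination of the chlorosulfite of the equatorial 8α-OH: the ring C–H bonds at C7 and C9 are gauche to the C8–O bond and only a C17 methyl hydrogen can stand anti-periplanar, so the exocyclic alkene dominates (any Δ7 isomer formed is compound 6 and is carried along), and the basic, non-cationic conditions prevent capture of a C8 cation by the C13 carbonyl.

**Step 3**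
Reactants: 5 exocyclic alkene
Product: 6 endocyclic alkene 14,15-dinorlabd-7-en-13-one
Conditions: chloro[N,N′-bis(3,5-di-tert-butylsalicylidene)-1,2-cyclohexanediaminato]cobalt, (C36H52N2O2)CoCl (3 mol%), PhSiH3 (5 mol%), benzene, rt
Reagents that add atoms: none
Why: Metal-hydride hydrogen-atom-transfer olefin isomerisation (Shenvi type): the cobalt hydride gives H to C17 and the tertiary C8 radical returns a hydrogen from the accessible C7 methylene rather than the neopentyl C9–H, so the double bond moves one position to the trisubstituted Δ7 alkene under neutral conditions that leave C9 and the ketone alone.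

**Step 4**
Reactants: 6 endocyclic alkene
Product: 7 dienone (11E)-14,15-dinorlabda-7,11-dien-13-one
Conditions: IBX (2.5 equiv), DMSO/fluorobenzene (1:2), 70 °C
Reagents that add atoms: none
Why: IBX-mediated α,β-dehydrogenation of a ketone (Nicolaou type): only enolisation toward C12 has a β-hydrogen to lose, so the conjugated (E)-enone forms, and the unactivated Δ7 alkene is inert to IBX.

**Step 5**
Reactants: 7 dienone
Product: 8 ketol (11E)-8α-hydroxy-14,15-dinorlabd-11-ene-7,13-dione
Conditions: RuCl3 (1 mol%), 2KHSO5·KHSO4·K2SO4 (Oxone), NaHCO3, EtOAc/MeCN/H2O (6:6:1), rt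
Reagents that add atoms: potassium peroxymonosulfate KHSO5 (the oxidant in 2KHSO5·KHSO4·K2SO4; its oxygen is passed on through RuO4 made in the flask), [K+].[O-]S(=O)(=O)OO
Why: RuO4-catalysed ketohydroxylation (Plietker type) of the electron-rich trisubstituted Δ7 alkene in preference to the electron-poor enone: the [3+2] addition occurs on the α face opposite the axial C10 methyl, so the new tertiary C8–O bond is 8α (methyl 8β), and the secondary ruthenate at C7 is oxidised on to the ketone.

**Step 6**
Reactants: 8 ketol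
Product: 11 acetoxy ketol (11E)-6α-acetoxy-8α-hydroxy-14,15-dinorlabd-11-ene-7,13-dione, via silylene enol ether 9 (not isolated), via acetoxysilyl ether 10 (not isolated)
Conditions: iPr2Si(OTf)2 (1.05 equiv), Et3N (2.2 equiv), CH2Cl2, −78 → 0 °C; then Pb(OAc)4 (1.1 equiv), −20 °C → rt; then HF·pyridine, THF, 0 °C
Reagents that add atoms: lead tetraacetate Pb(OAc)4, CC(=O)O[Pb](OC(C)=O)(OC(C)=O)OC(C)=O
Why: Proposed new method: the tertiary 8α-OH is silylated by iPr2Si(OTf)2 and the remaining Si–OTf can then reach only the neighbouring C7 carbonyl (five-membered ring), so Et3N enolises that ketone alone (toward C6, its only α-CH2) and the C13 enone stays as it is; Pb(OAc)4 then attacks the tethered enol ether on the α face (the β face of C6 is blocked by the axial methyls on C4 and C10) and transfers acetate to C6 to give the equatorial 6α-acetate, with silicon leaving as an acetoxysilyl ether that HF removes; the closest known reactions are soft enolisation with a silyl triflate and an amine and the Rubottom-type Pb(OAc)4 acetoxylation of trialkylsilyl enol ethers, the new element being the hydroxyl-tethered silylene that chooses between two ketones.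

**Step 7**
Reactants: 11 acetoxy ketol
Product: 12 target (11E)-6α-acetoxy-7β,8α-dihydroxy-14,15-dinorlabd-11-en-13-one
Conditions: Me4NBH(OAc)3 (5 equiv), MeCN/AcOH (1:1), −25 °C
Reagents that add atoms: none
Why: Hydroxyl-directed triacetoxyborohydride reduction (Evans–Saksena type): the 8α-OH exchanges onto boron and delivers hydride to C7 from the α face, which is also the sterically favoured axial trajectory, giving the equatorial 7β-OH trans to the 8α-OH, while the enone and the acetate, having no neighbouring hydroxyl, are not reduced.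

**Compound list**
1 | sclareol, (13R)-labd-14-ene-8α,13-diol | C=C[C@](C)(O)CC[C@H]1[C@](C)(O)CC[C@H]2C(C)(C)CCC[C@@]21C | starting material
2 | (13R)-labdane-8α,13,14,15-tetraol (C14 epimers) | OCC(O)[C@](C)(O)CC[C@H]1[C@](C)(O)CC[C@H]2C(C)(C)CCC[C@@]21C | intermediate
3 | (13R)-8α,13-dihydroxy-15-norlabdan-14-al | O=C[C@](C)(O)CC[C@H]1[C@](C)(O)CC[C@H]2C(C)(C)CCC[C@@]21C | intermediate
4 | 8α-hydroxy-14,15-dinorlabdan-13-one | CC(=O)CC[C@H]1[C@](C)(O)CC[C@H]2C(C)(C)CCC[C@@]21C | intermediate
5 | 14,15-dinorlabd-8(17)-en-13-one | CC(=O)CC[C@H]1C(=C)CC[C@H]2C(C)(C)CCC[C@@]21C | intermediate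
6 | 14,15-dinorlabd-7-en-13-one | CC(=O)CC[C@H]1C(C)=CC[C@H]2C(C)(C)CCC[C@@]21C | intermediate
7 | (11E)-14,15-dinorlabda-7,11-dien-13-one | CC(=O)/C=C/[C@H]1C(C)=CC[C@H]2C(C)(C)CCC[C@@]21C | intermediate
8 | (11E)-8α-hydroxy-14,15-dinorlabd-11-ene-7,13-dione | CC(=O)/C=C/[C@H]1[C@](C)(O)C(=O)C[C@H]2C(C)(C)CCC[C@@]21C | intermediate
9 | (11E)-7,8α-[(diisopropylsilanediyl)bis(oxy)]-14,15-dinorlabda-6,11-dien-13-one (cyclic silylene enol ether) | CC(=O)/C=C/[C@H]1[C@]3(C)O[Si](C(C)C)(C(C)C)OC3=C[C@H]2C(C)(C)CCC[C@@]21C | intermediate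
10 | (11E)-6α-acetoxy-8α-[acetoxy(diisopropyl)silyloxy]-14,15-dinorlabd-11-ene-7,13-dione | CC(=O)/C=C/[C@H]1[C@](C)(O[Si](OC(C)=O)(C(C)C)C(C)C)C(=O)[C@H](OC(C)=O)[C@H]2C(C)(C)CCC[C@@]21C | intermediate
11 | (11E)-6α-acetoxy-8α-hydroxy-14,15-dinorlabd-11-ene-7,13-dione | CC(=O)/C=C/[C@H]1[C@](C)(O)C(=O)[C@H](OC(C)=O)[C@H]2C(C)(C)CCC[C@@]21C | intermediate
12 | CNP0136046.1, (11E)-6α-acetoxy-7β,8α-dihydroxy-14,15-dinorlabd-11-en-13-one | CC(=O)/C=C/[C@H]1[C@](C)(O)[C@@H](O)[C@H](OC(C)=O)[C@H]2C(C)(C)CCC[C@@]21C | target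

**Step count**
Total steps: 7. Longest linear sequence: 7 (from sclareol).

**Steps most likely to fail**

Step 6 (the proposed new method). The silylene may not close onto the C7 carbonyl, the ketol may rearrange, or the acetoxylation may be unselective. The fallback uses known chemistry only; it sets out from 6 and comes back at 11. Ketohydroxylation of 6 (RuCl3 cat., 2KHSO5·KHSO4·K2SO4, NaHCO3, EtOAc/MeCN/H2O) gives 8α-hydroxy-14,15-dinorlabdane-7,13-dione F3. PPTS in toluene with 4 Å sieves at 80 °C closes the 8α-hydroxyl onto the C13 ketone to give the cyclic enol ether 8α,13-epoxy-14,15-dinorlabd-12-en-7-one F4, which masks both the side-chain ketone and the tertiary alcohol. LiN(SiMe3)2 in THF at −78 °C, then 2-(phenylsulfonyl)-3-phenyloxaziridine, hydroxylates the only possible enolate from the α face to give 6α-hydroxy-8α,13-epoxy-14,15-dinorlabd-12-en-7-one F5. Ac2O, pyridine and DMAP give 6α-acetoxy-8α,13-epoxy-14,15-dinorlabd-12-en-7-one F6. PhSeCl with NaHCO3 in THF/H2O at 0 °C puts selenium on C12 of the enol ether and water opens the ring to 6α-acetoxy-8α-hydroxy-12-(phenylselanyl)-14,15-dinorlabdane-7,13-dione F7. H2O2 and pyridine in CH2Cl2 at 0 °C eliminate the selenoxide to the (E)-enone 11.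

Step 5. RuO4 may also attack the enone or cleave the alkene. The fallback sets out from 7 and comes back at 8. OsO4 (2 mol%) with N-methylmorpholine N-oxide in acetone/H2O, which discriminates far better between the electron-rich and the electron-poor alkene, adds from the α face to give (11E)-7α,8α-dihydroxy-14,15-dinorlabd-11-en-13-one F2. IBX in DMSO at rt then oxidises the secondary 7α-hydroxyl without glycol cleavage to give 8.

Step 4. IBX dehydrogenation of an acyclic methyl ketone may be low-yielding, or may over-oxidise at the doubly activated C9–H. The fallback sets out from 6 and comes back at 7. TMSCl, NaI and Et3N in MeCN at rt give the thermodynamic enol ether (12Z)-13-(trimethylsilyloxy)-14,15-dinorlabda-7,12-diene F1. Pd(OAc)2 (divalent palladium, 10 mol%) under O2 in DMSO at rt (Saegusa–Ito oxidation) then gives the (E)-enone 7.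

**Further compounds**
F1 | step 4 | (12Z)-13-(trimethylsilyloxy)-14,15-dinorlabda-7,12-diene | C/C(O[Si](C)(C)C)=C/C[C@H]1C(C)=CC[C@H]2C(C)(C)CCC[C@@]21C
F2 | step 5 | (11E)-7α,8α-dihydroxy-14,15-dinorlabd-11-en-13-one | CC(=O)/C=C/[C@H]1[C@](C)(O)[C@H](O)C[C@H]2C(C)(C)CCC[C@@]21C
F3 | step 6 | 8α-hydroxy-14,15-dinorlabdane-7,13-dione | CC(=O)CC[C@H]1[C@](C)(O)C(=O)C[C@H]2C(C)(C)CCC[C@@]21C
F4 | step 6 | 8α,13-epoxy-14,15-dinorlabd-12-en-7-one | CC3=CC[C@H]1[C@](C)(O3)C(=O)C[C@H]2C(C)(C)CCC[C@@]21C
F5 | step 6 | 6α-hydroxy-8α,13-epoxy-14,15-dinorlabd-12-en-7-one | CC3=CC[C@H]1[C@](C)(O3)C(=O)[C@H](O)[C@H]2C(C)(C)CCC[C@@]21C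
F6 | step 6 | 6α-acetoxy-8α,13-epoxy-14,15-dinorlabd-12-en-7-one | CC3=CC[C@H]1[C@](C)(O3)C(=O)[C@H](OC(C)=O)[C@H]2C(C)(C)CCC[C@@]21C
F7 | step 6 | 6α-acetoxy-8α-hydroxy-12-(phenylselanyl)-14,15-dinorlabdane-7,13-dione (C12 epimers) | CC(=O)C([Se]c3ccccc3)C[C@H]1[C@](C)(O)C(=O)[C@H](OC(C)=O)[C@H]2C(C)(C)CCC[C@@]21C
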